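## Retrosynthetic overview

1. The pyran ring is closed last, by O2–C3 bond formation: C3 is first fixed at the carbonyl oxidation level as a vinylogous amide, so that the C1 hydroxyl can only close a six-membered ring (the free enynol would be expected to close 5-exo to a furan).
2. C4a–C4 is disconnected to a carvone-derived ketol and (E)-pent-3-en-1-yne. The isopropenyl group is excised in a light-driven, copper-catalysed radical alkynylation. C8a–C1 comes from a formaldehyde aldol.
3. C6 and C7 are derived from (R)-carvone by Luche reduction, hydroxyl-directed epoxidation, Mitsunobu esterification (inversion at C6) and ester-assisted epoxide opening (inversion at C7). The C4a centre that steered them is then sacrificed.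
4. The aryl acid comes from 2,4-dihydroxy-6-methylbenzaldehyde by silylation, methylation and oxidation.
5. Ring order: the carbocycle is bought as carvone; the pyran is formed in the final step.

Convention: carbocycle atoms carry the target numbering (C4a, C5, C6, C7, C8, C8a; pyran C1, O2, C3, C4). β is the ring face that carries O6 and O7 in the target, α the opposite face. Ar = 2-methoxy-6-methyl-4-(triisopropylsilyloxy)phenyl.

Assumption: (E)-pent-3-en-1-yne is bought as the pure E isomer.

## Route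

Step 1
Reactants: 1 2,4-dihydroxy-6-methylbenzaldehyde
Product: 2 2-hydroxy-6-methyl-4-(triisopropylsilyloxy)benzaldehyde
Conditions: TIPSCl, imidazole, CH2Cl2, 0 °C
Reagents that add atoms: triisopropylsilyl chloride, CC(C)[Si](Cl)(C(C)C)C(C)C
Why: Selective O-silylation of the more acidic, non-chelated para phenol, the ortho phenol being hydrogen-bonded to the aldehyde.

Step 2
Reactants: 2 2-hydroxy-6-methyl-4-(triisopropylsilyloxy)benzaldehyde
Product: 3 2-methoxy-6-methyl-4-(triisopropylsilyloxy)benzaldehyde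
Conditions: MeI, Ag2O, MeCN, rt, dark
Reagents that add atoms: iodomethane, CI
Why: Purdie O-methylation of the chelated phenol under non-basic conditions that leave the aryl silyl ether intact.

Step 3
Reactants: 3 2-methoxy-6-methyl-4-(triisopropylsilyloxy)benzaldehyde
Product: 4 2-methoxy-6-methyl-4-(triisopropylsilyloxy)benzoic acid
Conditions: NaClO2, NaH2PO4, 2-methylbut-2-ene, t-BuOH/H2O, 0 °C to rt
Reagents that add atoms: sodium chlorite, [Na+].[O-]Cl=O
Why: Pinnick oxidation of the aldehyde, with the alkene scavenging HOCl so that the electron-rich ring is not chlorinated.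

Step 4
Reactants: 5 (R)-(−)-carvone
Product: 6 (1R,5R)-cis-carveol (6α-OH; 4aα-isopropenyl)
Conditions: NaBH4, CeCl3·7H2O, MeOH, −78 to 0 °C
Reagents that add atoms: none
Why: Luche 1,2-reduction in which hydride adds axially to the half-chair with equatorial isopropenyl, so the C6 carbinol is set cis to the bought C4a stereocentre.

Step 5
Reactants: 6 (1R,5R)-cis-carveol
Product: 7 cis-epoxy alcohol (6α-OH; 7α,8α-epoxide; 4aα-isopropenyl)
Conditions: VO(acac)2 (2 mol%), t-BuOOH, CH2Cl2, 0 °C to rt
Reagents that add atoms: tert-butyl hydroperoxide, CC(C)(C)OO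
Why: Hydroxyl-directed vanadium-catalysed epoxidation delivers oxygen syn to the C6 hydroxyl (sets C7 and C8) and leaves the isopropenyl group untouched.

Step 6
Reactants: 7 cis-epoxy alcohol; 4 2-methoxy-6-methyl-4-(triisopropylsilyloxy)benzoic acid
Product: 8 trans-epoxy ester (6β-OC(O)Ar; 7α,8α-epoxide; 4aα-isopropenyl)
Conditions: PPh3, DIAD, toluene, 0 to 40 °C
Reagents that add atoms: none
Why: Mitsunobu esterification, in which the carboxylate oxygen (not the di-ortho-substituted acyl carbon) is the nucleophile and SN2 inversion sets the final C6 configuration, trans to the epoxide.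

Step 7
Reactants: 8 trans-epoxy ester
Product: 11 ketol (6β-OC(O)Ar; 7β-OH; 7α-CH3; C8 ketone; 4aα-isopropenyl), via dioxolanylium ion 9 (not isolated), via diol ester 10 (not isolated)
Conditions: TsOH·H2O (10 mol%), THF/H2O (10:1), 0 °C to rt; then DMSO, IBX (1.5 equiv), rt
Reagents that add atoms: water, O
Why: Anchimerically assisted epoxide opening, in which the trans ester carbonyl attacks the tertiary C7 from the β face (inversion, sets C7) to a cis-fused dioxolanylium ion that hydrolyses to the axial C6 ester and free 7β-OH, after which IBX oxidises only the secondary C8 alcohol without glycol cleavage.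

Step 8
Reactants: 11 ketol
Product: 13 C8a-(tert-butyldimethylsilyloxymethyl) ketol (C8a epimers), via hydroxymethyl ketol 12 (not isolated)
Conditions: LiN(SiMe3)2 (2.2 equiv), THF, −78 °C; CH2O (gas); AcOH; then TBSCl, imidazole, DMF, 0 °C
Reagents that add atoms: formaldehyde, C=O; tert-butyldimethylsilyl chloride, CC(C)(C)[Si](C)(C)Cl
Why: Aldol addition to formaldehyde, in which the enolate can form only at C8a because C7 is quaternary, the silylamide base spares the toluate methyl, and the primary alcohol is then silylated selectively (the C8a centre is lost later).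

Step 9
Reactants: 13 C8a-(tert-butyldimethylsilyloxymethyl) ketol; 14 (E)-pent-3-en-1-yne
Product: 16 C4a-[(E)-pent-3-en-1-ynyl] ketone (C4a and C8a epimers), via methoxy hydroperoxide 15 (not isolated)
Conditions: O3, CH2Cl2/MeOH (5:1), −78 °C, N2 purge; then 14 (3 equiv), Cu(MeCN)4PF6 (10 mol%), 1,10-phenanthroline (12 mol%), K2CO3 (20 mol%), MeCN, 450 nm LEDs, −20 °C to rt
Reagents that add atoms: none
Why: Proposed new method: photoinduced copper-catalysed dealkenylative alkynylation, in which Criegee ozonolysis in methanol turns the isopropenyl group into the α-methoxy hydroperoxide, the blue-light-excited monovalent copper acetylide of 14 reduces its O–O bond, the alkoxy radical loses methyl acetate by β-scission, and the secondary C4a radical is captured by the divalent copper acetylide and reductively eliminated from trivalent copper to forge C4a–C4 (the C4a configuration is no longer needed); the closest known reaction types are the iron- or copper-mediated dealkenylative functionalisations of ozonolysis-derived hydroperoxides and the photoinduced copper-catalysed coupling of alkyl radicals with terminal alkynes.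

Step 10
Reactants: 16 C4a-[(E)-pent-3-en-1-ynyl] ketone
Product: 17 enynone (C8a=C4a; C8a-CH2OTBS; C4a-pentenynyl)
Conditions: IBX (2.5 equiv), 4-methoxypyridine N-oxide (2.5 equiv), DMSO, rt to 40 °C
Reagents that add atoms: none
Why: IBX ketone α,β-dehydrogenation, where only C8a carries an α-hydrogen and the β-hydrogen is tertiary and propargylic, so the tetrasubstituted enynone forms and both scrambled centres become sp2.

Step 11
Reactants: 17 enynone
Product: 18 vinylogous amide (C3-pyrrolidinyl dienone; mixture of C3=C4 isomers)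
Conditions: pyrrolidine (1.5 equiv), MeOH, 0 °C to rt
Reagents that add atoms: pyrrolidine, C1CCNC1
Why: Aza-Michael 1,6-addition to the enynone places the amine on the alkyne terminus through the conjugated π-system, fixing C3 at the carbonyl oxidation level and pre-empting 5-exo closure to a furan.

Step 12
Reactants: 18 vinylogous amide
Product: 21 comazaphilone G, via hydroxy enaminone 19 (not isolated), via cyclic aminal 20 (not isolated)
Conditions: HF·pyridine, pyridine, THF, 0 °C to rt
Reagents that add atoms: none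
Why: Global desilylation followed by amine–alcohol exchange, in which C4-protonation gives the iminium ion, the C1 hydroxyl adds to C3 (6-exo-trig) and loss of pyrrolidine leaves the doubly vinylogous ester, the ring size being dictated by the iminium carbon.

## Compound list

1 | 2,4-dihydroxy-6-methylbenzaldehyde | Cc1cc(O)cc(O)c1C=O | starting material
2 | 2-hydroxy-6-methyl-4-(triisopropylsilyloxy)benzaldehyde | Cc1cc(O[Si](C(C)C)(C(C)C)C(C)C)cc(O)c1C=O | intermediate
3 | 2-methoxy-6-methyl-4-(triisopropylsilyloxy)benzaldehyde | COc1cc(O[Si](C(C)C)(C(C)C)C(C)C)cc(C)c1C=O | intermediate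
4 | 2-methoxy-6-methyl-4-(triisopropylsilyloxy)benzoic acid | COc1cc(O[Si](C(C)C)(C(C)C)C(C)C)cc(C)c1C(=O)O | intermediate
5 | (R)-(−)-carvone, (5R)-2-methyl-5-(prop-1-en-2-yl)cyclohex-2-en-1-one | CC1=CC[C@H](CC1=O)C(C)=C | starting material
6 | (−)-cis-carveol, (1R,5R)-2-methyl-5-(prop-1-en-2-yl)cyclohex-2-en-1-ol | C1C=C(C)[C@H](O)C[C@@H]1C(C)=C | intermediate
7 | 1-methyl-4-(prop-1-en-2-yl)-7-oxabicyclo[4.1.0]heptan-2-ol with OH, epoxide O and isopropenyl all α | C1[C@@H]2O[C@]2(C)[C@H](O)C[C@@H]1C(C)=C | intermediate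
8 | aryl ester of the C6-epimer of 7: 6β-OC(O)Ar, 7α,8α-epoxide, 4aα-isopropenyl | C1[C@@H]2O[C@]2(C)[C@@H](OC(=O)c3c(C)cc(O[Si](C(C)C)(C(C)C)C(C)C)cc3OC)C[C@@H]1C(C)=C | intermediate
9 | cis-fused 2-aryl-1,3-dioxolan-2-ylium ion bridging O6 and O7 (both β), 8α-OH, as tosylate | C1[C@H](O)[C@@]2(C)[O+]=C(c3c(C)cc(O[Si](C(C)C)(C(C)C)C(C)C)cc3OC)O[C@H]2C[C@@H]1C(C)=C.Cc1ccc(cc1)S(=O)(=O)[O-] | intermediate
10 | diol ester: 6β-OC(O)Ar, 7β-OH, 7α-CH3, 8α-OH, 4aα-isopropenyl | C1[C@H](O)[C@@](C)(O)[C@@H](OC(=O)c3c(C)cc(O[Si](C(C)C)(C(C)C)C(C)C)cc3OC)C[C@@H]1C(C)=C | intermediate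
11 | ketol: 2-hydroxy-2-methyl-3-oxo-5-(prop-1-en-2-yl)cyclohexyl ester of 4 (6β-OC(O)Ar, 7β-OH, C8 ketone, 4aα-isopropenyl) | C1C(=O)[C@@](C)(O)[C@@H](OC(=O)c3c(C)cc(O[Si](C(C)C)(C(C)C)C(C)C)cc3OC)C[C@@H]1C(C)=C | intermediate
12 | C8a-hydroxymethyl derivative of 11 (C8a epimers) | OCC1C(=O)[C@@](C)(O)[C@@H](OC(=O)c3c(C)cc(O[Si](C(C)C)(C(C)C)C(C)C)cc3OC)C[C@@H]1C(C)=C | intermediate
13 | C8a-(tert-butyldimethylsilyloxymethyl) derivative of 11 (C8a epimers) | CC(C)(C)[Si](C)(C)OCC1C(=O)[C@@](C)(O)[C@@H](OC(=O)c3c(C)cc(O[Si](C(C)C)(C(C)C)C(C)C)cc3OC)C[C@@H]1C(C)=C | intermediate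
14 | (E)-pent-3-en-1-yne | C/C=C/C#C | starting material
15 | α-methoxy hydroperoxide of 13: C4a–C(CH3)(OCH3)OOH (epimers) | CC(C)(C)[Si](C)(C)OCC1C(=O)[C@@](C)(O)[C@@H](OC(=O)c3c(C)cc(O[Si](C(C)C)(C(C)C)C(C)C)cc3OC)C[C@@H]1C(C)(OC)OO | intermediate
16 | C4a-[(E)-pent-3-en-1-ynyl] ketone (C4a and C8a epimers) | CC(C)(C)[Si](C)(C)OCC1C(=O)[C@@](C)(O)[C@@H](OC(=O)c3c(C)cc(O[Si](C(C)C)(C(C)C)C(C)C)cc3OC)CC1C#C/C=C/C | intermediate
17 | enynone: (6S,7S)-6-aroyloxy-7-hydroxy-7-methyl-8a-(TBS-oxymethyl)-4a-[(E)-pent-3-en-1-ynyl]cyclohex-4a(8a)-en-8-one | C/C=C/C#CC1=C(CO[Si](C)(C)C(C)(C)C)C(=O)[C@@](C)(O)[C@@H](OC(=O)c3c(C)cc(O[Si](C(C)C)(C(C)C)C(C)C)cc3OC)C1 | intermediate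
18 | vinylogous amide: C4a-[2-(pyrrolidin-1-yl)penta-1,3-dienyl] enone (C3=C4 isomers) | C/C=C/C(N4CCCC4)=CC1=C(CO[Si](C)(C)C(C)(C)C)C(=O)[C@@](C)(O)[C@@H](OC(=O)c3c(C)cc(O[Si](C(C)C)(C(C)C)C(C)C)cc3OC)C1 | intermediate
19 | desilylated vinylogous amide (free C1–OH and free phenol) | C/C=C/C(N4CCCC4)=CC1=C(CO)C(=O)[C@@](C)(O)[C@@H](OC(=O)c3c(C)cc(O)cc3OC)C1 | intermediate
20 | cyclic N,O-aminal: 3-(pyrrolidin-1-yl)-3,4-dihydro-1H-isochromene (C3 epimers) | C/C=C/C1(N4CCCC4)CC2=C(CO1)C(=O)[C@@](C)(O)[C@@H](OC(=O)c3c(C)cc(O)cc3OC)C2 | intermediate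
21 | comazaphilone G, (6S,7S)-7-hydroxy-7-methyl-8-oxo-3-[(E)-prop-1-enyl]-5,6,7,8-tetrahydro-1H-isochromen-6-yl 4-hydroxy-2-methoxy-6-methylbenzoate | C/C=C/C1=CC2=C(CO1)C(=O)[C@@](C)(O)[C@@H](OC(=O)c1c(C)cc(O)cc1OC)C2 | target

## Step count and risks

Total steps: 12. Longest linear sequence: 10 (steps 1, 2, 3, 6, 7, 8, 9, 10, 11, 12; the carvone branch is 9).

The three steps most likely to fail:

Step 6 (Mitsunobu at a carbinol flanked by a fully substituted epoxide carbon, with a hindered acid). The fallback sets out from 7. Tf2O and pyridine in CH2Cl2 at −40 °C give the secondary 6α-triflate F1. This is displaced with inversion by acid 4 in the presence of Cs2CO3 and 18-crown-6 in toluene/DMF at −20 to 0 °C (stepwise sulfonate displacement instead of in-situ phosphonium activation). It comes back to the route at 8.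

Step 9 (the proposed new photochemical alkynylation). Likely failure modes are Glaser coupling of 14, radical addition to the enyne, and oxidation of the C4a radical to the alkene. The fallback uses known chemistry and sets out from 13. Ozonolysis in CH2Cl2/MeOH gives the same hydroperoxide 15. Cu(OAc)2·H2O and FeSO4·7H2O then effect the known dealkenylative desaturation and give the 2-(silyloxymethyl) enone F2. Nickel-catalysed conjugate alkynylation (Ni(acac)2, DIBAL-H, Et2O, 0 °C) with dimethyl[(E)-pent-3-en-1-ynyl]alumane F3, made in the flask from 14, n-BuLi and Me2AlCl, comes back to the route at 16.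

Step 10 (IBX dehydrogenation to a tetrasubstituted enynone; slow enolisation or over-oxidation are possible). The fallback sets out from 16. Soft enolisation with TMSOTf and Et3N in CH2Cl2 gives the bis-trimethylsilyl compound F4 (C8 enol silane and O7 silyl ether). Saegusa–Ito oxidation with Pd(OAc)2 in MeCN gives the O7-silylated enynone F5. A citric acid wash removes its silyl ether, and the sequence comes back to the route at 17.

Further compounds

F1 | step 6 | 6α-trifluoromethanesulfonate of 7 (7α,8α-epoxide; 4aα-isopropenyl) | C1[C@@H]2O[C@]2(C)[C@H](OS(=O)(=O)C(F)(F)F)C[C@@H]1C(C)=C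
F2 | step 9 | (6S,7S)-6-aroyloxy-7-hydroxy-7-methyl-8a-(TBS-oxymethyl)cyclohex-4a(8a)-en-8-one | C1=C(CO[Si](C)(C)C(C)(C)C)C(=O)[C@@](C)(O)[C@@H](OC(=O)c3c(C)cc(O[Si](C(C)C)(C(C)C)C(C)C)cc3OC)C1
F3 | step 9 | dimethyl[(E)-pent-3-en-1-yn-1-yl]alumane | C/C=C/C#C[Al](C)C
F4 | step 10 | C8 trimethylsilyl enol ether and O7 trimethylsilyl ether of 16 (C4a epimers) | CC(C)(C)[Si](C)(C)OCC1=C(O[Si](C)(C)C)[C@@](C)(O[Si](C)(C)C)[C@@H](OC(=O)c3c(C)cc(O[Si](C(C)C)(C(C)C)C(C)C)cc3OC)CC1C#C/C=C/C
F5 | step 10 | O7 trimethylsilyl ether of 17 | C/C=C/C#CC1=C(CO[Si](C)(C)C(C)(C)C)C(=O)[C@@](C)(O[Si](C)(C)C)[C@@H](OC(=O)c3c(C)cc(O[Si](C(C)C)(C(C)C)C(C)C)cc3OC)C1
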